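**Assumption:** the target has no stereocentre (it is achiral), so the given SMILES is its only stereoisomer and no stereocontrol is needed.

## Retrosynthetic overview

1. Target 11 comes from its ring B benzyl ester 10 by hydrogenolysis.
2. Key disconnection of 10: the aryl C5–O bond of the depside link, made by dehydrogenative coupling of the ring A acid 6 (O–H) with the only free ring position (C5–H) of the ring B phenol 4.
3. Acid 6 comes from 4 by 4-O-methylation (5) and debenzylation, so 4 is the common precursor of both rings.
4. 4 comes from benzyl orsellinate 2 by C3 formylation, and 2 from orsellinic acid 1.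
5. No ring is built: both benzene rings come intact from 1, ring B first (as 4), ring A derived from it.

## Route

Step 1
Reactants: 1 orsellinic acid (2,4-dihydroxy-6-methylbenzoic acid)
Product: 2 benzyl orsellinate (benzyl 2,4-dihydroxy-6-methylbenzoate)
Conditions: BnBr (1.05 equiv), KHCO3 (1.2 equiv), DMF, rt, 18 h
Reagents that add atoms: benzyl bromide, BrCc1ccccc1
Why: Carboxylate O-alkylation (SN2 esterification); hydrogen carbonate deprotonates only the carboxylic acid, so the two phenols are not benzylated.

Step 2
Reactants: 2 benzyl orsellinate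
Product: 4 benzyl haematommate (benzyl 3-formyl-2,4-dihydroxy-6-methylbenzoate), via chloro(methoxy)methyl arene 3 (not isolated)
Conditions: Cl2CHOMe (1.3 equiv), TiCl4 (2.5 equiv), CH2Cl2, −10 → 0 °C, 1 h; then ice-cold 1 M HCl
Reagents that add atoms: dichloromethyl methyl ether, COC(Cl)Cl; water, O
Why: Rieche formylation (electrophilic aromatic substitution): titanium chelation of the 2-O/ester pair fixes the ring bonds so that C3, ortho to both hydroxyls, is attacked in preference to C5 (the orientation of the classical Gattermann route to haematommate esters), and the α-chloro ether 3 is hydrolysed on work-up.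

Step 3
Reactants: 4 benzyl haematommate
Product: 5 benzyl 3-formyl-2-hydroxy-4-methoxy-6-methylbenzoate
Conditions: MeI (1.1 equiv), K2CO3 (1.0 equiv), acetone, rt, 12 h
Reagents that add atoms: iodomethane, CI
Why: Williamson ether synthesis: with one equivalent of base the 4-OH, which has only one ortho substituent, is alkylated, while the 2-OH, held between the ester and aldehyde carbonyls, is strongly chelated and doubly hindered.

Step 4
Reactants: 5 benzyl 3-formyl-2-hydroxy-4-methoxy-6-methylbenzoate
Product: 6 3-formyl-2-hydroxy-4-methoxy-6-methylbenzoic acid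
Conditions: H2 (1 atm), 10% Pd/C, EtOAc, rt, stopped after 1 equiv H2 (about 30 min); used without heating
Reagents that add atoms: none
Why: Catalytic hydrogenolysis of the benzylic ester C–O bond is much faster than reduction of the chelated, electron-rich aryl aldehyde, as is usual for formyl-bearing depside acids.

Step 5
Reactants: 6 3-formyl-2-hydroxy-4-methoxy-6-methylbenzoic acid; 4 benzyl haematommate
Product: 10 benzyl 3-formyl-5-[(3-formyl-2-hydroxy-4-methoxy-6-methylbenzoyl)oxy]-2,4-dihydroxy-6-methylbenzoate, via hydroxy(aroyloxy)iodane 7 (not isolated), via aryloxy(aroyloxy)iodane 8 (not isolated), via acyloxy dienone 9 (not isolated)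
Conditions: 6 (1.1 equiv), PhIO (iodosylbenzene, 1.1 equiv), 4 Å MS, CH2Cl2, 0 °C, 30 min; then 4 (1.0 equiv), −20 °C → rt, 4 h
Reagents that add atoms: none
Why: Proposed new method: a cross-dehydrogenative aryl C–H/acid O–H coupling in which acid 6 depolymerises PhIO to the hydroxy(aroyloxy)iodane 7, the less hindered 4-OH of 4 condenses on trivalent iodine (water goes to the sieves) to give 8, and the iodine-bound carboxylate is delivered within the complex to C5, the only unsubstituted carbon of ring B (ortho to the iodine-bound oxygen, para to the 2-OH), with loss of PhI as leaving group; dienone 9 carries H at C5 and re-aromatises at once to 10, which has no free ring position left and cannot react again, while ring A of 6 has no C–H ortho to its single, doubly chelated OH and so cannot follow this inner-sphere path in non-ionising CH2Cl2; the closest known reaction types are the Wessely-type ortho-acetoxylation of phenols with PhI(OAc)2 or Pb(OAc)4 and the ortho-benzoyloxylation of phenols by dibenzoyl peroxide, neither of which has been used with a complex acid as the limiting acyloxy partner to make a depside.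

Step 6
Reactants: 10 benzyl ester of the target
Product: 11 3-formyl-5-[(3-formyl-2-hydroxy-4-methoxy-6-methylbenzoyl)oxy]-2,4-dihydroxy-6-methylbenzoic acid
Conditions: H2 (1 atm), 10% Pd/C, EtOAc, rt, stopped after 1 equiv H2 (about 30 min); filtered through Celite, crystallised
Reagents that add atoms: none
Why: Catalytic hydrogenolysis removes only the benzyl ester; the aryl ester link, the methyl ether and the two chelated aldehydes are untouched when the uptake is limited to one equivalent.

## Compound list

1 | orsellinic acid (2,4-dihydroxy-6-methylbenzoic acid) | Cc1cc(O)cc(O)c1C(=O)O | starting material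
2 | benzyl orsellinate (benzyl 2,4-dihydroxy-6-methylbenzoate) | Cc1cc(O)cc(O)c1C(=O)OCc1ccccc1 | intermediate
3 | benzyl 3-[chloro(methoxy)methyl]-2,4-dihydroxy-6-methylbenzoate (racemic, titanium-bound, transient) | COC(Cl)c1c(O)cc(C)c(C(=O)OCc2ccccc2)c1O | intermediate (not isolated)
4 | benzyl haematommate (benzyl 3-formyl-2,4-dihydroxy-6-methylbenzoate) | Cc1cc(O)c(C=O)c(O)c1C(=O)OCc1ccccc1 | intermediate
5 | benzyl 3-formyl-2-hydroxy-4-methoxy-6-methylbenzoate | COc1cc(C)c(C(=O)OCc2ccccc2)c(O)c1C=O | intermediate
6 | 3-formyl-2-hydroxy-4-methoxy-6-methylbenzoic acid | COc1cc(C)c(C(=O)O)c(O)c1C=O | intermediate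
7 | hydroxy(phenyl)iodanyl 3-formyl-2-hydroxy-4-methoxy-6-methylbenzoate, PhI(OH)(O2C–ring A), trivalent iodine | OI(c1ccccc1)OC(=O)c1c(C)cc(OC)c(C=O)c1O | intermediate (not isolated)
8 | mixed phenyliodane PhI(O–ring B)(O2C–ring A): trivalent iodine bound to the 4-oxygen of 4 and to the carboxylate of 6 | O=C(OI(c1ccccc1)Oc1cc(C)c(C(=O)OCc2ccccc2)c(O)c1C=O)c1c(C)cc(OC)c(C=O)c1O | intermediate (not isolated)
9 | cyclohexa-2,4-dienone tautomer of 10: C4 is a ketone, C5 is sp3 and carries H and the aroyloxy group (racemic, transient) | O=C1C(C=O)=C(O)C(C(=O)OCc2ccccc2)=C(C)C1OC(=O)c1c(C)cc(OC)c(C=O)c1O | intermediate (not isolated)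
10 | benzyl 3-formyl-5-[(3-formyl-2-hydroxy-4-methoxy-6-methylbenzoyl)oxy]-2,4-dihydroxy-6-methylbenzoate | COc1cc(C)c(C(=O)Oc2c(C)c(C(=O)OCc3ccccc3)c(O)c(C=O)c2O)c(O)c1C=O | intermediate
11 | 3-formyl-5-[(3-formyl-2-hydroxy-4-methoxy-6-methylbenzoyl)oxy]-2,4-dihydroxy-6-methylbenzoic acid | COc1cc(C)c(C(=O)Oc2c(C)c(C(=O)O)c(O)c(C=O)c2O)c(O)c1C=O | target

## Step count and risks

Total steps: 6. Longest linear sequence: 6 (1 → 2 → 4 → 5 → 6 → 10 → 11); 4 is used twice, as ring B partner and as precursor of ring A.

**Step 5 (the proposed new coupling).** The chelated phenol 4 may exchange slowly on trivalent iodine. Ring A of 6 could be attacked at its own C5 (para to its OH) by an outer-sphere path. The product could be oxidised further to a quinone if water is present. Fallback with known chemistry, setting out from 4 and 6 and coming back at 10: Elbs persulfate oxidation of 4 (K2S2O8, aqueous KOH, 5–15 °C) introduces oxygen para to the 2-OH, giving potassium 3-[(benzyloxy)carbonyl]-5-formyl-4,6-dihydroxy-2-methylphenyl sulfate F1, which is not isolated. Hydrolysis with 2 M HCl at 50 °C gives benzyl 3-formyl-2,4,5-trihydroxy-6-methylbenzoate F2. Its 5-OH is the only hydroxyl not chelated to a carbonyl, so classical depside esterification with 6 (DCC, Et2O/toluene, 0 °C → rt) gives 10. This makes the acyl C–O bond instead of the aryl C–O bond and costs one extra step.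

**Step 3 (mono-methylation of 4).** Both hydroxyls of 4 are chelated, so 2-O-methyl and dimethyl ethers may form beside 5. Fallback, setting out from 2 and coming back at 5, with the order of methylation and formylation inverted: 2 is methylated first (MeI, K2CO3, acetone, rt), where the 4-OH is the only non-chelated hydroxyl, giving benzyl 2-hydroxy-4-methoxy-6-methylbenzoate (benzyl everninate) F3. Casnati–Skattebøl formylation (MgCl2, Et3N, paraformaldehyde, MeCN, reflux) then delivers formaldehyde only ortho to the magnesium phenoxide, and the single free ortho position of the 2-OH is C3, giving 5.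

**Step 2 (formylation of 2).** The 5-formyl isomer or a dialdehyde may form, and TiCl4 may cleave some benzyl ester. Fallback, setting out from 2 and coming back at 4, replacing Lewis-acid substitution on the free resorcinol by a phenoxide-templated formylation on a masked substrate: the non-chelated 4-OH is protected (MOMCl, iPr2NEt, CH2Cl2, 0 °C) to give benzyl 2-hydroxy-4-(methoxymethoxy)-6-methylbenzoate F4. MgCl2/Et3N/paraformaldehyde in MeCN at reflux formylates ortho to the only free hydroxyl, at C3 (C5 is para to it and is not reached by the magnesium-templated mechanism), giving benzyl 3-formyl-2-hydroxy-4-(methoxymethoxy)-6-methylbenzoate F5. The acetal is removed with 2 M HCl in THF at rt to give 4.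

## Further compounds

F1 | step 5 | potassium 3-[(benzyloxy)carbonyl]-5-formyl-4,6-dihydroxy-2-methylphenyl sulfate | Cc1c(OS(=O)(=O)[O-])c(O)c(C=O)c(O)c1C(=O)OCc1ccccc1.[K+]
F2 | step 5 | benzyl 3-formyl-2,4,5-trihydroxy-6-methylbenzoate | Cc1c(O)c(O)c(C=O)c(O)c1C(=O)OCc1ccccc1
F3 | step 3 | benzyl 2-hydroxy-4-methoxy-6-methylbenzoate (benzyl everninate) | COc1cc(C)c(C(=O)OCc2ccccc2)c(O)c1
F4 | step 2 | benzyl 2-hydroxy-4-(methoxymethoxy)-6-methylbenzoate | COCOc1cc(C)c(C(=O)OCc2ccccc2)c(O)c1
F5 | step 2 | benzyl 3-formyl-2-hydroxy-4-(methoxymethoxy)-6-methylbenzoate | COCOc1cc(C)c(C(=O)OCc2ccccc2)c(O)c1C=O
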